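**Plan**
- Cuts: (i) the bond from furan C2 of the benzofuran to the methine C4 of the pentane chain; (ii) the C2–C3 bond of the chain together with the C2–O bond of the aryl carbinol (traced back to C2–B); (iii) the pyran ring of the chromene (O1–C2 and C4–C4a, back to an aryl propargyl ether) and the furan ring (O1–C2 and C3–C3a, back to an iodophenol and an ethyne unit).
- Enabling feature: the two stereogenic carbons of the chain (C2: aryl, Me, OH; C4: Me, H, furan C2) are 1,3-related and can both be carried as C–B bonds of a 1,3-bis(boronic ester). The furan ring has an acidic C2–H next to O1 and an enol-ether C2=C3 bond that accepts Br+ at C3, so the secondary C–B bond can be exchanged for the C4–C2(furan) bond by a 1,2-metallate shift.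
- Forward order: chromene ring (Claisen/oxa-6π), then ketone to (S)-carbinol carbamate; lithiation–borylation with propene-derived (S)-1,2-bis(boronate) joins C2–C3; the separately made, bis-silyl-masked benzofuran is coupled at the secondary boron; C–B oxidation and fluoride unmasking finish.
- Stereochemistry: C2 (R) comes from asymmetric ketone hydrogenation, relayed by stereospecific lithiation–borylation and retentive C–B oxidation. C4 (S) comes from enantioselective diboration of propene and is retained in the 1,2-shift.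

Key step: step 10

Assumption: the (R,R)-TADDOL-derived phosphonite ligand is taken to give the (S)-1,2-bis(boronate) from propene; if the sense of induction is the opposite, the (S,S)-ligand is used.
Remark: the two stereocentres are set by separate enantioselective steps, so any minor enantiomer of 8 or 11 appears as a diastereomer of 14 or 24 and should be removable by chromatography. Chain locants: C2 = aryl carbinol carbon, C4 = methine carbon.

Step 1
Reactants: 1 1-(4-hydroxy-2-methoxyphenyl)ethan-1-one; 2 3-chloro-3-methylbut-1-yne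
Product: 3 1-{2-methoxy-4-[(2-methylbut-3-yn-2-yl)oxy]phenyl}ethan-1-one
Conditions: K2CO3, KI (cat.), CuI (cat.), acetone, reflux
Reagents that add atoms: none
Why: Williamson-type O-propargylation of the acidic para-acylphenol with the tertiary propargylic chloride (copper-assisted substitution) should give the aryl 1,1-dimethylpropargyl ether, the methyl ketone not being enolised by carbonate.

Step 2
Reactants: 3 1-{2-methoxy-4-[(2-methylbut-3-yn-2-yl)oxy]phenyl}ethan-1-one
Product: 6 1-(7-methoxy-2,2-dimethyl-2H-chromen-6-yl)ethan-1-one, via ortho-allenylphenol 4 (not isolated), via ortho-quinone methide 5 (not isolated)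
Conditions: N,N-diethylaniline, 190 °C
Reagents that add atoms: none
Why: Aryl propargyl ether Claisen rearrangement to 4, 1,5-hydrogen shift to 5 and oxa-6π electrocyclisation should close the 2,2-dimethyl-2H-pyran ring, the [3,3] shift being expected at the unflanked carbon para to OMe (not at the carbon between the two oxygens), which gives the linear 6-acetyl-7-methoxy pattern.

Step 3
Reactants: 6 1-(7-methoxy-2,2-dimethyl-2H-chromen-6-yl)ethan-1-one
Product: 7 (1S)-1-(7-methoxy-2,2-dimethyl-2H-chromen-6-yl)ethan-1-ol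
Conditions: trans-RuCl2[(R)-xylbinap][(R)-daipen] (cat.), KOtBu, H2 (8 atm), i-PrOH, rt
Reagents that add atoms: none
Why: Noyori asymmetric hydrogenation (outer-sphere hydride/proton transfer) reduces only the polar C=O bond, the (R)-diphosphine/(R)-diamine pairing should give the (S)-1-arylethanol by the aryl/methyl discrimination known for acetophenones, and the basic medium spares the chromene C3=C4 bond and the ionisable electron-rich benzylic alcohol.

Step 4
Reactants: 7 (1S)-1-(7-methoxy-2,2-dimethyl-2H-chromen-6-yl)ethan-1-ol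
Product: 8 (1S)-1-(7-methoxy-2,2-dimethyl-2H-chromen-6-yl)ethyl N,N-diisopropylcarbamate
Conditions: i-Pr2NCOCl, Et3N, toluene, reflux
Reagents that add atoms: N,N-diisopropylcarbamoyl chloride, CC(C)N(C(C)C)C(Cl)=O
Why: O-Carbamoylation (nucleophilic acyl substitution) installs the directing and leaving group for the lithiation–borylation without touching the stereocentre.

Step 5
Reactants: 9 propene; 10 bis(pinacolato)diboron
Product: 11 (S)-2,2'-(propane-1,2-diyl)bis(4,4,5,5-tetramethyl-1,3,2-dioxaborolane)
Conditions: Pt(dba)3 (1 mol %), (R,R)-3,5-diisopropylphenyl-TADDOL phenylphosphonite (1.2 mol %), THF, 60 °C, sealed vessel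
Reagents that add atoms: none
Why: Platinum-catalysed enantioselective 1,2-diboration of a terminal alkene (B–B oxidative addition to zerovalent platinum, ligand-controlled face-selective insertion of propene, reductive elimination) should set the secondary C–B stereocentre as (S).

Step 6
Reactants: 8 (1S)-1-(7-methoxy-2,2-dimethyl-2H-chromen-6-yl)ethyl N,N-diisopropylcarbamate; 11 (S)-2,2'-(propane-1,2-diyl)bis(4,4,5,5-tetramethyl-1,3,2-dioxaborolane)
Product: 14 2,2'-[(2S,4S)-2-(7-methoxy-2,2-dimethyl-2H-chromen-6-yl)pentane-2,4-diyl]bis(4,4,5,5-tetramethyl-1,3,2-dioxaborolane), via lithiated carbamate 12 (not isolated), via boronate complex 13 (not isolated)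
Conditions: s-BuLi, Et2O, −78 °C; then 11, −78 °C; then MgBr2 in MeOH, −78 °C to rt
Reagents that add atoms: none
Why: Stereospecific lithiation–borylation (Matteson-type 1,2-metallate rearrangement): carbamate-directed deprotonation gives the configurationally stable benzylic lithium 12 with retention, 12 adds with retention to the less hindered primary boron of 11 to give 13, and the anti-periplanar 1,2-shift of the CH2 group with loss of the carbamate (invertive at carbon, helped by MgBr2/MeOH) should form the C2–C3 bond and the tertiary (S) C–B centre while the secondary (S) C–B centre is a spectator.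

Step 7
Reactants: 15 1-(2,4-dihydroxyphenyl)ethan-1-one
Product: 16 1-(2,4-dihydroxy-5-iodophenyl)ethan-1-one
Conditions: ICl, AcOH, rt
Reagents that add atoms: iodine monochloride, ClI
Why: Electrophilic aromatic iodination under acidic conditions should occur at C5, para to the chelated 2-OH and ortho to the 4-OH, in preference to the hindered C3 between the two hydroxyl groups.

Step 8
Reactants: 16 1-(2,4-dihydroxy-5-iodophenyl)ethan-1-one; 17 ethynyltrimethylsilane
Product: 19 1-(6-hydroxy-1-benzofuran-5-yl)ethan-1-one, via silylalkynyl phenol 18 (not isolated)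
Conditions: PdCl2(PPh3)2 (cat.), CuI (cat.), Et3N, DMF, rt; then TBAF, 70 °C
Reagents that add atoms: none
Why: Sonogashira coupling followed by fluoride-induced desilylation and 5-endo-dig attack of the 4-phenoxide on the alkyne should give the 2,3-unsubstituted benzofuran, and since only the 4-OH is ortho to the alkyne the linear 5-acetyl-6-hydroxy isomer is the only one possible.

Step 9
Reactants: 19 1-(6-hydroxy-1-benzofuran-5-yl)ethan-1-one
Product: 20 triisopropyl[(5-{1-[(triisopropylsilyl)oxy]ethenyl}-1-benzofuran-6-yl)oxy]silane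
Conditions: TIPSOTf (2.5 equiv), Et3N, CH2Cl2, 0 °C to rt
Reagents that add atoms: triisopropylsilyl trifluoromethanesulfonate, CC(C)[Si](C(C)C)(C(C)C)OS(=O)(=O)C(F)(F)F
Why: Silyl triflate/amine silylation (O-silylation of the phenol and soft enolisation of the methyl ketone) masks both sites as groups that tolerate organolithiums and are removed together by fluoride.

Step 10
Reactants: 20 triisopropyl[(5-{1-[(triisopropylsilyl)oxy]ethenyl}-1-benzofuran-6-yl)oxy]silane; 14 2,2'-[(2S,4S)-2-(7-methoxy-2,2-dimethyl-2H-chromen-6-yl)pentane-2,4-diyl]bis(4,4,5,5-tetramethyl-1,3,2-dioxaborolane)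
Product: 23 2-[(2S,4S)-2-(7-methoxy-2,2-dimethyl-2H-chromen-6-yl)-4-(6-[(triisopropylsilyl)oxy]-5-{1-[(triisopropylsilyl)oxy]ethenyl}-1-benzofuran-2-yl)pentan-2-yl]-4,4,5,5-tetramethyl-1,3,2-dioxaborolane, via 2-lithiobenzofuran 21 (not isolated), via boronate complex 22 (not isolated)
Conditions: n-BuLi (1.05 equiv), THF, −78 °C; then 14, −78 °C; then NBS (1.05 equiv), THF, −78 °C to rt
Reagents that add atoms: none
Why: n-BuLi removes the C2–H of the furan ring of 20 (the most acidic C–H, next to O1) to give 21, which adds to the secondary boron of 14 to give the tetracoordinate boronate complex 22. NBS then delivers Br+ to C3 of the electron-rich furan ring; the oxocarbenium character developing at C2 (stabilised by O1) triggers a 1,2-shift of the sec-alkyl group from boron to C2, and loss of bromide and the boron residue restores the aromatic furan. The closest known reaction type is the transition-metal-free, enantiospecific sp2–sp3 coupling of secondary boronic esters with lithiated furans and benzofurans (a Zweifel-type 1,2-metallate rearrangement). No ring is closed and no new stereocentre is created: the migrating carbon keeps its configuration, so the (S) C–B centre of 14 should become the (S) methine C4, and C2 is untouched. The step needs site selectivity between the two boron atoms, secured by the tertiary benzylic boron sitting on a quaternary carbon beside the ortho-methoxyaryl group while the secondary boron is open to the planar aryllithium, and chemoselectivity of NBS, secured by the much higher nucleophilicity of the anionic boronate over the silyl enol ether and the chromene C3=C4 bond at −78 °C with one equivalent of NBS.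

Step 11
Reactants: 23 the tertiary boronic ester from step 10
Product: 24 (2R,4S)-2-(7-methoxy-2,2-dimethyl-2H-chromen-6-yl)-4-(6-[(triisopropylsilyl)oxy]-5-{1-[(triisopropylsilyl)oxy]ethenyl}-1-benzofuran-2-yl)pentan-2-ol
Conditions: 30% H2O2, 2 M NaOH, THF, 0 °C
Reagents that add atoms: hydrogen peroxide, OO
Why: Hydroperoxide oxidation of the C–B bond (1,2-shift of carbon from boron to oxygen with retention) should give the (R)-carbinol, and it is run before any fluoride treatment (which would protodeboronate the benzylic boronate) and before the ketone is unmasked (so no Dakin oxidation of an ortho-hydroxyaryl ketone can occur).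

Step 12
Reactants: 24 (2R,4S)-2-(7-methoxy-2,2-dimethyl-2H-chromen-6-yl)-4-(6-[(triisopropylsilyl)oxy]-5-{1-[(triisopropylsilyl)oxy]ethenyl}-1-benzofuran-2-yl)pentan-2-ol
Product: 25 1-{6-hydroxy-2-[(2S,4R)-4-hydroxy-4-(7-methoxy-2,2-dimethyl-2H-chromen-6-yl)pentan-2-yl]-1-benzofuran-5-yl}ethan-1-one
Conditions: TBAF (2.5 equiv), THF, 0 °C to rt; aq. NH4Cl work-up
Reagents that add atoms: none
Why: Fluoride-mediated desilylation cleaves the aryl silyl ether and the silyl enol ether (the enolate is protonated to the methyl ketone on work-up) under non-acidic conditions that spare the acid-labile tertiary benzylic alcohol and the chromene.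

**Compound list**
1 | 1-(4-hydroxy-2-methoxyphenyl)ethan-1-one | CC(=O)c1ccc(O)cc1OC | starting material
2 | 3-chloro-3-methylbut-1-yne | CC(C)(Cl)C#C | starting material
3 | 1-{2-methoxy-4-[(2-methylbut-3-yn-2-yl)oxy]phenyl}ethan-1-one | CC(=O)c1ccc(OC(C)(C)C#C)cc1OC | intermediate
4 | 1-[4-hydroxy-2-methoxy-5-(3-methylbuta-1,2-dien-1-yl)phenyl]ethan-1-one (ortho-allenylphenol) | CC(=O)c1cc(C=C=C(C)C)c(O)cc1OC | intermediate
5 | (6Z)-4-acetyl-3-methoxy-6-(3-methylbut-2-en-1-ylidene)cyclohexa-2,4-dien-1-one (ortho-quinone methide) | CC(=O)C1=C/C(=C/C=C(C)C)C(=O)C=C1OC | intermediate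
6 | 1-(7-methoxy-2,2-dimethyl-2H-chromen-6-yl)ethan-1-one (encecalin) | COc1cc2c(cc1C(C)=O)C=CC(C)(C)O2 | intermediate
7 | (1S)-1-(7-methoxy-2,2-dimethyl-2H-chromen-6-yl)ethan-1-ol | COc1cc2c(cc1[C@H](C)O)C=CC(C)(C)O2 | intermediate
8 | (1S)-1-(7-methoxy-2,2-dimethyl-2H-chromen-6-yl)ethyl N,N-diisopropylcarbamate | COc1cc2c(cc1[C@H](C)OC(=O)N(C(C)C)C(C)C)C=CC(C)(C)O2 | intermediate
9 | propene | CC=C | starting material
10 | bis(pinacolato)diboron | CC1(C)OB(OC1(C)C)B1OC(C)(C)C(C)(C)O1 | starting material
11 | (S)-2,2'-(propane-1,2-diyl)bis(4,4,5,5-tetramethyl-1,3,2-dioxaborolane) | CC1(C)OB(C[C@H](C)B2OC(C)(C)C(C)(C)O2)OC1(C)C | intermediate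
12 | (S)-α-lithio derivative of carbamate 8 | COc1cc2c(cc1[C@]([Li])(C)OC(=O)N(C(C)C)C(C)C)C=CC(C)(C)O2 | intermediate
13 | lithium boronate complex of 12 at the primary boron of 11 | [Li+].COc1cc2c(cc1[C@](C)(OC(=O)N(C(C)C)C(C)C)[B-]3(C[C@H](C)B4OC(C)(C)C(C)(C)O4)OC(C)(C)C(C)(C)O3)C=CC(C)(C)O2 | intermediate
14 | 2,2'-[(2S,4S)-2-(7-methoxy-2,2-dimethyl-2H-chromen-6-yl)pentane-2,4-diyl]bis(4,4,5,5-tetramethyl-1,3,2-dioxaborolane) | COc1cc2c(cc1[C@](C)(B3OC(C)(C)C(C)(C)O3)C[C@H](C)B3OC(C)(C)C(C)(C)O3)C=CC(C)(C)O2 | intermediate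
15 | 1-(2,4-dihydroxyphenyl)ethan-1-one | CC(=O)c1ccc(O)cc1O | starting material
16 | 1-(2,4-dihydroxy-5-iodophenyl)ethan-1-one | CC(=O)c1cc(I)c(O)cc1O | intermediate
17 | ethynyltrimethylsilane | C#C[Si](C)(C)C | starting material
18 | 1-{2,4-dihydroxy-5-[(trimethylsilyl)ethynyl]phenyl}ethan-1-one | CC(=O)c1cc(C#C[Si](C)(C)C)c(O)cc1O | intermediate
19 | 1-(6-hydroxy-1-benzofuran-5-yl)ethan-1-one | CC(=O)c1cc2ccoc2cc1O | intermediate
20 | triisopropyl[(5-{1-[(triisopropylsilyl)oxy]ethenyl}-1-benzofuran-6-yl)oxy]silane | C=C(O[Si](C(C)C)(C(C)C)C(C)C)c1cc2ccoc2cc1O[Si](C(C)C)(C(C)C)C(C)C | intermediate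
21 | 2-lithio derivative of benzofuran 20 | C=C(O[Si](C(C)C)(C(C)C)C(C)C)c1cc2cc([Li])oc2cc1O[Si](C(C)C)(C(C)C)C(C)C | intermediate
22 | lithium boronate complex of 21 at the secondary boron of 14 | [Li+].COc1cc2c(cc1[C@](C)(B3OC(C)(C)C(C)(C)O3)C[C@H](C)[B-]3(OC(C)(C)C(C)(C)O3)c3cc4cc(C(=C)O[Si](C(C)C)(C(C)C)C(C)C)c(O[Si](C(C)C)(C(C)C)C(C)C)cc4o3)C=CC(C)(C)O2 | intermediate
23 | 2-[(2S,4S)-2-(7-methoxy-2,2-dimethyl-2H-chromen-6-yl)-4-(6-[(triisopropylsilyl)oxy]-5-{1-[(triisopropylsilyl)oxy]ethenyl}-1-benzofuran-2-yl)pentan-2-yl]-4,4,5,5-tetramethyl-1,3,2-dioxaborolane | COc1cc2c(cc1[C@](C)(B3OC(C)(C)C(C)(C)O3)C[C@H](C)c3cc4cc(C(=C)O[Si](C(C)C)(C(C)C)C(C)C)c(O[Si](C(C)C)(C(C)C)C(C)C)cc4o3)C=CC(C)(C)O2 | intermediate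
24 | (2R,4S)-2-(7-methoxy-2,2-dimethyl-2H-chromen-6-yl)-4-(6-[(triisopropylsilyl)oxy]-5-{1-[(triisopropylsilyl)oxy]ethenyl}-1-benzofuran-2-yl)pentan-2-ol | COc1cc2c(cc1[C@](C)(O)C[C@H](C)c3cc4cc(C(=C)O[Si](C(C)C)(C(C)C)C(C)C)c(O[Si](C(C)C)(C(C)C)C(C)C)cc4o3)C=CC(C)(C)O2 | intermediate
25 | 1-{6-hydroxy-2-[(2S,4R)-4-hydroxy-4-(7-methoxy-2,2-dimethyl-2H-chromen-6-yl)pentan-2-yl]-1-benzofuran-5-yl}ethan-1-one | COc1cc2c(cc1[C@](C)(O)C[C@H](C)c1cc3cc(C(C)=O)c(O)cc3o1)C=CC(C)(C)O2 | target

Total step count: 12. Longest linear sequence: 8 steps (1, 2, 3, 4, 6, 10, 11, 12).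

**Steps most likely to fail**

Step 10. The risk is loss of site selectivity in boronate-complex formation (addition of the aryllithium to the tertiary benzylic boron, or to both boron atoms) and diversion of NBS to bromination of the silyl enol ether or the chromene double bond. The fallback sets out from 6 and comes back to the route at 25; it carries the tertiary oxygen instead of a second boron, so only one boron is present at the coupling. Ketone 6 is allylated by catalytic asymmetric allylboration (B-allyl-1,3,2-dioxaborinane, 3,3'-dibromo-BINOL catalyst of the enantiomer that delivers the (R)-carbinol) to give (2R)-2-(7-methoxy-2,2-dimethyl-2H-chromen-6-yl)pent-4-en-2-ol F1. Silylation (TESOTf, 2,6-lutidine) gives triethyl{[(2R)-2-(7-methoxy-2,2-dimethyl-2H-chromen-6-yl)pent-4-en-2-yl]oxy}silane F2. CuCl/chiral bisphosphine-catalysed enantioselective Markovnikov protoboration of the terminal alkene (B2pin2, KOMe, MeOH) gives triethyl{[(2R,4S)-2-(7-methoxy-2,2-dimethyl-2H-chromen-6-yl)-4-(4,4,5,5-tetramethyl-1,3,2-dioxaborolan-2-yl)pentan-2-yl]oxy}silane F3. Addition of 21 gives the lithium boronate complex of 21 and F3 F4, and NBS then gives the triethylsilyl ether of 24 F5 by the same retentive 1,2-shift. TBAF removes all three silyl groups and gives 25.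

Step 6. The risk is slow or reversible capture of the hindered lithiated benzylic carbamate by the branched bis(boronate), so that the organolithium racemises or decomposes on warming, or attack at the secondary boron of 11. The fallback sets out from 8 and comes back at 14; the second C–B stereocentre is then made by catalyst-controlled hydroboration and not imported from propene. Lithiation of 8 as before and capture of 12 with the small allylboronic acid pinacol ester gives the lithium boronate complex of 12 and allylboronic acid pinacol ester F6. Its 1,2-shift (MgBr2/MeOH) gives 2-[(2S)-2-(7-methoxy-2,2-dimethyl-2H-chromen-6-yl)pent-4-en-2-yl]-4,4,5,5-tetramethyl-1,3,2-dioxaborolane F7. CuCl/chiral bisphosphine-catalysed enantioselective Markovnikov protoboration of the terminal alkene of F7 (B2pin2, KOMe, MeOH) should then give 14.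

Step 5. The risk is weak facial discrimination with the smallest monosubstituted alkene and loss of the gaseous substrate, leading to low enantiomeric purity or incomplete conversion. The fallback sets out from 10 and comes back at 11. Pt(PPh3)4-catalysed cis-diboration of propyne with 10 gives (E)-2,2'-(prop-1-ene-1,2-diyl)bis(4,4,5,5-tetramethyl-1,3,2-dioxaborolane) F8, a non-volatile alkene with the two boron atoms cis. Rhodium-catalysed asymmetric hydrogenation of F8 ([Rh(nbd)2]BF4, Walphos-type ferrocenyl diphosphine of the enantiomer that gives the (S)-product, H2, toluene) should give 11.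

**Further compounds**
F1 | step 10 | (2R)-2-(7-methoxy-2,2-dimethyl-2H-chromen-6-yl)pent-4-en-2-ol | COc1cc2c(cc1[C@](C)(O)CC=C)C=CC(C)(C)O2
F2 | step 10 | triethyl{[(2R)-2-(7-methoxy-2,2-dimethyl-2H-chromen-6-yl)pent-4-en-2-yl]oxy}silane | COc1cc2c(cc1[C@](C)(O[Si](CC)(CC)CC)CC=C)C=CC(C)(C)O2
F3 | step 10 | triethyl{[(2R,4S)-2-(7-methoxy-2,2-dimethyl-2H-chromen-6-yl)-4-(4,4,5,5-tetramethyl-1,3,2-dioxaborolan-2-yl)pentan-2-yl]oxy}silane | COc1cc2c(cc1[C@](C)(O[Si](CC)(CC)CC)C[C@H](C)B3OC(C)(C)C(C)(C)O3)C=CC(C)(C)O2
F4 | step 10 | lithium boronate complex of 21 and F3 | [Li+].COc1cc2c(cc1[C@](C)(O[Si](CC)(CC)CC)C[C@H](C)[B-]3(OC(C)(C)C(C)(C)O3)c3cc4cc(C(=C)O[Si](C(C)C)(C(C)C)C(C)C)c(O[Si](C(C)C)(C(C)C)C(C)C)cc4o3)C=CC(C)(C)O2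
F5 | step 10 | triethylsilyl ether of 24 | COc1cc2c(cc1[C@](C)(O[Si](CC)(CC)CC)C[C@H](C)c3cc4cc(C(=C)O[Si](C(C)C)(C(C)C)C(C)C)c(O[Si](C(C)C)(C(C)C)C(C)C)cc4o3)C=CC(C)(C)O2
F6 | step 6 | lithium boronate complex of 12 and allylboronic acid pinacol ester | [Li+].COc1cc2c(cc1[C@](C)(OC(=O)N(C(C)C)C(C)C)[B-]3(CC=C)OC(C)(C)C(C)(C)O3)C=CC(C)(C)O2
F7 | step 6 | 2-[(2S)-2-(7-methoxy-2,2-dimethyl-2H-chromen-6-yl)pent-4-en-2-yl]-4,4,5,5-tetramethyl-1,3,2-dioxaborolane | COc1cc2c(cc1[C@](C)(B3OC(C)(C)C(C)(C)O3)CC=C)C=CC(C)(C)O2
F8 | step 5 | (E)-2,2'-(prop-1-ene-1,2-diyl)bis(4,4,5,5-tetramethyl-1,3,2-dioxaborolane), boron atoms cis | C/C(B1OC(C)(C)C(C)(C)O1)=C/B1OC(C)(C)C(C)(C)O1
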